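**Plan**

Ring A is numbered C1 (carbonyl, between C2 and C6), C2 (butanoyl), C3 and C5 (enol oxygens), C4 (quaternary: methyl, prenyl) and C6 (CH2 bridge). Ring B is numbered C1' (on the bridge), C2'/C6' (OH), C3' (H), C4' (OMe) and C5' (butanoyl).
Retrosynthesis: the two enol caps of ring A are removed; ring B is opened at C5'–C6' to an acylketene stored as a 2,2-dimethyl-1,3-dioxin-4-one; the CH2–C6 bond is cut; ring A is cut at C2–C3 (Claisen) and C5–C6 (acylation) back to a 2-methyl-2-prenylmalonic half-ester and heptane-2,4-dione.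
Enabling feature: ring B is an acylphloroglucinol, a folded tetraketide chain C6'–C1'–C2'–C3'–C4'–C5'–CO. Its single O-methyl (on C4') can be written into the open chain as a β-methoxy enone, which leaves C5' as the only nucleophile that can reach the ketene carbon C6'.
Forward: ring A is built first (steps 1–4) and the dioxinone arm separately (steps 5–9). They are joined at the CH2 bridge (step 10), ring A is capped (step 11), ring B is closed last by thermolysis (step 12) and the caps are removed (step 13).
Stereochemistry: the only stereocentre, quaternary C4 (R), comes from enzymatic desymmetrisation of a prochiral malonate (step 2). Using the acid carbon as C5 and the ester carbon as C3 fixes which flank carries the butanoyl group, and a carbon without hydrogen cannot epimerise later.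

Key step: step 12

Remark: pig liver esterase is assumed to cleave the ester group that gives the (R)-half-ester 4; the descriptor stays (R) to the end because the ester-derived carbon keeps the higher priority in every intermediate.
Remark: ring A of 8, 21 and 27 is a set of fast-exchanging enol tautomers, drawn like the target; bis-enol ether 22 is drawn as the 3,5-di-O-alkyl isomer, and a regioisomeric bis-ether formed beside it would behave the same way in steps 12 and 13.

Step 1
Reactants: 1 dimethyl 2-methylmalonate; 2 prenyl bromide (1-bromo-3-methylbut-2-ene)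
Product: 3 dimethyl 2-methyl-2-(3-methylbut-2-en-1-yl)malonate
Conditions: NaH, THF, 0 °C → rt
Reagents that add atoms: none
Why: Malonic ester alkylation of the enolate (formed with NaH) by a reactive allylic bromide installs the prenyl group and creates the future quaternary carbon, still prochiral.

Step 2
Reactants: 3 dimethyl 2-methyl-2-(3-methylbut-2-en-1-yl)malonate
Product: 4 (R)-3-methoxy-2-methyl-2-(3-methylbut-2-en-1-yl)-3-oxopropanoic acid
Conditions: pig liver esterase, NaH2PO4/Na2HPO4 buffer (pH 7.5), DMSO (10 vol%), 25 °C, pH-stat with 1 M NaOH; then HCl to pH 2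
Reagents that add atoms: water (O)
Why: Enzymatic desymmetrisation of a prochiral 2,2-disubstituted malonate hydrolyses one of the two enantiotopic ester groups, so the quaternary stereocentre is set by the enzyme's discrimination between the methyl and prenyl substituents.

Step 3
Reactants: 4 (R)-half-ester; 5 heptane-2,4-dione
Product: 7 methyl (R)-2-methyl-2-(3-methylbut-2-en-1-yl)-3,5,7-trioxodecanoate, via acyl imidazolide 6 (not isolated)
Conditions: 4, CDI, THF, rt; 5 (2.5 equiv), LiN(i-Pr)2 (5 equiv), THF, 0 °C, then 6 at −78 → 0 °C; 1 M HCl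
Reagents that add atoms: none
Why: C-acylation of a β-diketone 1,3-dianion at its terminal methyl carbon extends the chain; the acyl imidazolide reacts far faster than the neopentyl-type methyl ester, so the acid carbon becomes C5 and the ester carbon is kept for C3.

Step 4
Reactants: 7 triketo ester
Product: 8 (R)-2-butanoyl-3,5-dihydroxy-4-methyl-4-(3-methylbut-2-en-1-yl)cyclohexa-2,5-dien-1-one (ring A monomer, enol form of the 1,3,5-trione)
Conditions: t-BuOK (2.5 equiv), THF, 0 → 40 °C; 1 M HCl
Reagents that add atoms: none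
Why: Intramolecular Claisen (Dieckmann-type) condensation, in which the carbon between the C1 ketone and the butanoyl group attacks the ester in a 6-exo closure, gives ring A with the butanoyl group already on C2; the non-nucleophilic base avoids retro-Claisen cleavage and the quaternary centre is untouched.

Step 5
Reactants: 9 2,2,6-trimethyl-4H-1,3-dioxin-4-one
Product: 10 5-iodo-2,2,6-trimethyl-4H-1,3-dioxin-4-one
Conditions: NIS, AcOH, rt, dark
Reagents that add atoms: N-iodosuccinimide (O=C1CCC(=O)N1I)
Why: Electrophilic iodination of the push–pull enol ether occurs at C5, the α-carbon of the β-alkoxy enoate, as is usual for 6-alkyl dioxinones.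

Step 6
Reactants: 10 5-iodo-2,2,6-trimethyl-4H-1,3-dioxin-4-one
Product: 13 5-{[tert-butyl(dimethyl)silyl]oxymethyl}-2,2,6-trimethyl-4H-1,3-dioxin-4-one, via dioxinonyl Grignard reagent 11 (not isolated), via hydroxymethyl dioxinone 12 (not isolated)
Conditions: i-PrMgCl·LiCl, THF, −30 °C; CH2O (monomer in THF), −30 → 0 °C; TBSCl, imidazole, DMF, rt
Reagents that add atoms: formaldehyde (C=O); tert-butyl(chloro)dimethylsilane (CC(C)(C)[Si](C)(C)Cl)
Why: Iodine–magnesium exchange gives the 5-magnesiated dioxinone, which should persist at −30 °C; Grignard addition to formaldehyde supplies the bridge carbon, and the alkoxide is silylated in the same flask so that the next deprotonation meets no O–H.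

Step 7
Reactants: 14 butanoyl chloride; 15 1,1-dichloroethene
Product: 17 1,1-dichlorohex-1-en-3-one, via trichloro ketone 16 (not isolated)
Conditions: AlCl3, CH2Cl2, 0 °C → rt; then Et3N, Et2O, 0 °C
Reagents that add atoms: none
Why: Friedel–Crafts-type acylation of the alkene gives the β,β,β-trichloro ketone, which loses HCl by E1cB elimination to the β,β-dichlorovinyl ketone, a vinylogous acid chloride.

Step 8
Reactants: 13 silyl ether; 17 1,1-dichlorohex-1-en-3-one
Product: 19 5-{[tert-butyl(dimethyl)silyl]oxymethyl}-6-[(E)-2-methoxy-4-oxohept-2-en-1-yl]-2,2-dimethyl-4H-1,3-dioxin-4-one, via chloro enone 18 (not isolated)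
Conditions: LiN(i-Pr)2, THF, −78 °C; enolate added to 17 (1.5 equiv), THF, −78 °C; then MeOH, Et3N, DMAP (cat.), −78 °C → rt
Reagents that add atoms: methanol (CO)
Why: The γ-deprotonated (vinylogous) dioxinone enolate attacks the β-carbon of 17 by conjugate addition–elimination (ketovinylation), and methanol then replaces the remaining vinylic chloride in a second addition–elimination, which places the methoxy group on C4' by construction and should give the more stable (E)-β-methoxy enone; inverse addition at −78 °C keeps the electrophile in excess and limits loss of silanolate from the enolate.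

Step 9
Reactants: 19 silyl ether with methoxy enone arm
Product: 20 5-(bromomethyl)-6-[(E)-2-methoxy-4-oxohept-2-en-1-yl]-2,2-dimethyl-4H-1,3-dioxin-4-one
Conditions: Ph3PBr2, CH2Cl2, 0 °C → rt; used at once
Reagents that add atoms: triphenylphosphine dibromide (Br[P+](c1ccccc1)(c1ccccc1)c1ccccc1.[Br-])
Why: Appel-type substitution through the alkoxyphosphonium salt converts the primary allylic silyl ether directly into the bromide, so that no free hydroxyl, which could add to the neighbouring vinylogous ester, is ever present.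

Step 10
Reactants: 8 ring A monomer; 20 bromide
Product: 21 (R)-2-butanoyl-3,5-dihydroxy-6-({6-[(E)-2-methoxy-4-oxohept-2-en-1-yl]-2,2-dimethyl-4-oxo-4H-1,3-dioxin-5-yl}methyl)-4-methyl-4-(3-methylbut-2-en-1-yl)cyclohexa-2,5-dien-1-one
Conditions: 8 (1.3 equiv), NaOMe (1.3 equiv), MeOH, 0 °C; 20 in THF, 0 °C → rt
Reagents that add atoms: none
Why: SN2 C-alkylation of the β-triketone anion at C6, its only unsubstituted nucleophilic carbon, by a soft allylic bromide in a protic medium that favours carbon over oxygen; the triketonate is too weak a base to deprotonate the side chain of 20, and no free methoxide remains.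

Step 11
Reactants: 21 coupled triketone
Product: 22 (R)-2-butanoyl-3,5-bis(methoxymethoxy)-6-({6-[(E)-2-methoxy-4-oxohept-2-en-1-yl]-2,2-dimethyl-4-oxo-4H-1,3-dioxin-5-yl}methyl)-4-methyl-4-(3-methylbut-2-en-1-yl)cyclohexa-2,5-dien-1-one
Conditions: MOMCl, i-Pr2NEt, CH2Cl2, 0 °C → rt
Reagents that add atoms: chloromethyl methyl ether (COCCl)
Why: O-alkylation of both acidic enols by a hard alkylating agent caps ring A (C2 and C6 are fully substituted, so only oxygen reacts); methoxymethyl is chosen over methyl because it is cleaved later at the acetal carbon and not at the hindered ring carbons C3 and C5.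

Step 12
Reactants: 22 dioxinone with capped ring A
Product: 26 (R)-2-butanoyl-6-[(3-butanoyl-2,6-dihydroxy-4-methoxyphenyl)methyl]-3,5-bis(methoxymethoxy)-4-methyl-4-(3-methylbut-2-en-1-yl)cyclohexa-2,5-dien-1-one, via acylketene 23 (not isolated), via dienylketene 24 (not isolated), via cyclohexadienone 25 (not isolated)
Conditions: toluene (5 mM), 110 °C, N2 stream
Reagents that add atoms: none
Why: Retro-hetero-Diels–Alder loss of acetone gives acylketene 23, whose C2' ketone enolises toward C3' to dienylketene 24 (C6'=C1', C2'=C3', C4'=C5'); thermal disrotatory 6π-electrocyclisation joins C5' to the ketene carbon C6' (in polar terms a 6-exo attack of the enol-ether carbon on the ketene) to give cyclohexa-2,4-dienone 25, and a proton shift from C5' aromatises it. The closest known reactions are the thermolysis of 2,2-dimethyl-1,3-dioxin-4-ones to acylketenes that are trapped intramolecularly, the C-acylation of enol ethers by acylketenes, and the electrocyclisation of dienylketenes to phenols in the Danheiser benzannulation. Ring B is the only ring closed and C5'–C6' the only new skeletal bond; no stereocentre is made, because C5' of 25 is sp3 only until it aromatises, and C4 of ring A is not involved. The step needs C–C bond formation at C5' in preference to O-acylation, ketene dimerisation or capture by ring A: the C4' oxygen is locked as a methyl ether so that C5' is the only nucleophile six atoms from the ketene carbon, both ring A enols are capped, high dilution suppresses bimolecular paths, and reversible [4+2] capture of the ketene by a carbonyl group would only regenerate a dioxinone. The enol-ether geometry is not decisive, since C5' carries H and the acyl group either way, and the methoxy group ends on C4' by construction.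

Step 13
Reactants: 26 capped dimer
Product: 27 (R)-2-butanoyl-6-[(3-butanoyl-2,6-dihydroxy-4-methoxyphenyl)methyl]-3,5-dihydroxy-4-methyl-4-(3-methylbut-2-en-1-yl)cyclohexa-2,5-dien-1-one (target)
Conditions: 0.5 M HCl, MeOH–H2O (4:1), rt
Reagents that add atoms: none
Why: Acid-catalysed acetal hydrolysis removes both methoxymethyl groups at the unhindered acetal carbon under conditions too mild for the aryl methyl ether, the prenyl group or the methylene bridge; the methanol co-solvent holds the released formaldehyde as its hemiacetal, away from the free C3' position of ring B.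

**Compound list**

1 | dimethyl 2-methylmalonate | COC(=O)C(C)C(=O)OC | starting material
2 | prenyl bromide (1-bromo-3-methylbut-2-ene) | CC(C)=CCBr | starting material
3 | dimethyl 2-methyl-2-(3-methylbut-2-en-1-yl)malonate | COC(=O)C(C)(CC=C(C)C)C(=O)OC | intermediate
4 | (R)-3-methoxy-2-methyl-2-(3-methylbut-2-en-1-yl)-3-oxopropanoic acid | COC(=O)[C@](C)(CC=C(C)C)C(=O)O | intermediate
5 | heptane-2,4-dione | CCCC(=O)CC(C)=O | starting material
6 | methyl (R)-2-(1H-imidazole-1-carbonyl)-2,5-dimethylhex-4-enoate (acyl imidazolide of 4) | COC(=O)[C@](C)(CC=C(C)C)C(=O)n1ccnc1 | intermediate (not isolated)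
7 | methyl (R)-2-methyl-2-(3-methylbut-2-en-1-yl)-3,5,7-trioxodecanoate | COC(=O)[C@](C)(CC=C(C)C)C(=O)CC(=O)CC(=O)CCC | intermediate
8 | (R)-2-butanoyl-3,5-dihydroxy-4-methyl-4-(3-methylbut-2-en-1-yl)cyclohexa-2,5-dien-1-one (ring A monomer) | CCCC(=O)C1=C(O)[C@](C)(CC=C(C)C)C(O)=CC1=O | intermediate
9 | 2,2,6-trimethyl-4H-1,3-dioxin-4-one | CC1=CC(=O)OC(C)(C)O1 | starting material
10 | 5-iodo-2,2,6-trimethyl-4H-1,3-dioxin-4-one | CC1=C(I)C(=O)OC(C)(C)O1 | intermediate
11 | chloro(2,2,6-trimethyl-4-oxo-4H-1,3-dioxin-5-yl)magnesium | CC1=C([Mg]Cl)C(=O)OC(C)(C)O1 | intermediate (not isolated)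
12 | 5-(hydroxymethyl)-2,2,6-trimethyl-4H-1,3-dioxin-4-one (present as its alkoxide) | CC1=C(CO)C(=O)OC(C)(C)O1 | intermediate (not isolated)
13 | 5-{[tert-butyl(dimethyl)silyl]oxymethyl}-2,2,6-trimethyl-4H-1,3-dioxin-4-one | CC1=C(CO[Si](C)(C)C(C)(C)C)C(=O)OC(C)(C)O1 | intermediate
14 | butanoyl chloride | CCCC(=O)Cl | starting material
15 | 1,1-dichloroethene | C=C(Cl)Cl | starting material
16 | 1,1,1-trichlorohexan-3-one | CCCC(=O)CC(Cl)(Cl)Cl | intermediate (not isolated)
17 | 1,1-dichlorohex-1-en-3-one | CCCC(=O)C=C(Cl)Cl | intermediate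
18 | 5-{[tert-butyl(dimethyl)silyl]oxymethyl}-6-(2-chloro-4-oxohept-2-en-1-yl)-2,2-dimethyl-4H-1,3-dioxin-4-one (E/Z mixture, geometry not defined) | CCCC(=O)C=C(Cl)CC1=C(CO[Si](C)(C)C(C)(C)C)C(=O)OC(C)(C)O1 | intermediate (not isolated)
19 | 5-{[tert-butyl(dimethyl)silyl]oxymethyl}-6-[(E)-2-methoxy-4-oxohept-2-en-1-yl]-2,2-dimethyl-4H-1,3-dioxin-4-one | CCCC(=O)/C=C(OC)\CC1=C(CO[Si](C)(C)C(C)(C)C)C(=O)OC(C)(C)O1 | intermediate
20 | 5-(bromomethyl)-6-[(E)-2-methoxy-4-oxohept-2-en-1-yl]-2,2-dimethyl-4H-1,3-dioxin-4-one | CCCC(=O)/C=C(OC)\CC1=C(CBr)C(=O)OC(C)(C)O1 | intermediate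
21 | (R)-2-butanoyl-3,5-dihydroxy-6-({6-[(E)-2-methoxy-4-oxohept-2-en-1-yl]-2,2-dimethyl-4-oxo-4H-1,3-dioxin-5-yl}methyl)-4-methyl-4-(3-methylbut-2-en-1-yl)cyclohexa-2,5-dien-1-one | CCCC(=O)C1=C(O)[C@](C)(CC=C(C)C)C(O)=C(CC2=C(C/C(OC)=C\C(=O)CCC)OC(C)(C)OC2=O)C1=O | intermediate
22 | 3,5-bis(methoxymethyl) enol ether of 21 (key-step precursor) | CCCC(=O)C1=C(OCOC)[C@](C)(CC=C(C)C)C(OCOC)=C(CC2=C(C/C(OC)=C\C(=O)CCC)OC(C)(C)OC2=O)C1=O | intermediate
23 | acylketene from 22 by loss of acetone: O=C=C(CH2–ring A)–CO–CH2–C(OMe)=CH–CO–Pr, ring A as in 22 | CCCC(=O)C1=C(OCOC)[C@](C)(CC=C(C)C)C(OCOC)=C(CC(=C=O)C(=O)C/C(OC)=C\C(=O)CCC)C1=O | intermediate (not isolated)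
24 | dienol tautomer of 23 (dienylketene; C1' and C4' cis on C2'=C3') | CCCC(=O)C1=C(OCOC)[C@](C)(CC=C(C)C)C(OCOC)=C(CC(=C=O)/C(O)=C\C(OC)=C/C(=O)CCC)C1=O | intermediate (not isolated)
25 | 6-butanoyl-3-hydroxy-5-methoxy-2-(ring A-methyl)cyclohexa-2,4-dien-1-one, ring A as in 22; C6 of this ring (C5') is a transient sp3 centre of undefined configuration | CCCC(=O)C1=C(OCOC)[C@](C)(CC=C(C)C)C(OCOC)=C(CC2=C(O)C=C(OC)C(C(=O)CCC)C2=O)C1=O | intermediate (not isolated)
26 | (R)-2-butanoyl-6-[(3-butanoyl-2,6-dihydroxy-4-methoxyphenyl)methyl]-3,5-bis(methoxymethoxy)-4-methyl-4-(3-methylbut-2-en-1-yl)cyclohexa-2,5-dien-1-one (key-step product) | CCCC(=O)C1=C(OCOC)[C@](C)(CC=C(C)C)C(OCOC)=C(Cc2c(O)cc(OC)c(C(=O)CCC)c2O)C1=O | intermediate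
27 | (R)-2-butanoyl-6-[(3-butanoyl-2,6-dihydroxy-4-methoxyphenyl)methyl]-3,5-dihydroxy-4-methyl-4-(3-methylbut-2-en-1-yl)cyclohexa-2,5-dien-1-one | CCCC(=O)C1=C(O)[C@](C)(CC=C(C)C)C(O)=C(Cc2c(O)cc(OC)c(C(=O)CCC)c2O)C1=O | target

**Step count and risks**

Total steps: 13. Longest linear sequence: 8 steps (1 → 27 through steps 1–4 and 10–13, or 9 → 27 through steps 5, 6, 8–13).

Step 12 (ring B closure). The ketene may be consumed by dimerisation or by an oxygen nucleophile before C5' reaches it, or the newly formed phenol may add to a ring A enol ether at 110 °C. The fallback brings ring B in already aromatic, which is the classical way to methylene-bridged acylphloroglucinols. It sets out from ring A monomer 8. 5-Methoxyresorcinol is acylated with butanoyl chloride 14 (AlCl3, Friedel–Crafts acylation) to 1-(2,4-dihydroxy-6-methoxyphenyl)butan-1-one F1, the isomer with the acyl group between OH and OMe, separated from the 2,6-dihydroxy isomer. Monomer 8 is aminomethylated at C6 with dimethylmethyleneiminium iodide (Mannich reaction) to (R)-2-butanoyl-6-[(dimethylamino)methyl]-3,5-dihydroxy-4-methyl-4-(3-methylbut-2-en-1-yl)cyclohexa-2,5-dien-1-one F2. Heating F2 with F1 in dioxane should expel dimethylamine, and the 6-methylene trione so formed should be captured by F1 at the ring carbon between its two hydroxyls. This gives 27 directly, so the route is rejoined at 27.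

Step 8 (side chain). The hard dienolate may add to the carbonyl group of 17 or merely deprotonate it, or the enolate may expel silanolate before it reacts. The fallback builds the methoxy enone from 13 by homologations of established type and comes back at 19. The dienolate of 13 (LiN(i-Pr)2) is carboxylated with CO2 to 2-[5-({[tert-butyl(dimethyl)silyl]oxy}methyl)-2,2-dimethyl-4-oxo-4H-1,3-dioxin-6-yl]acetic acid F3. Activation with CDI and decarboxylative Claisen condensation with Mg(O2CCH2COSEt)2 gives S-ethyl 4-[5-({[tert-butyl(dimethyl)silyl]oxy}methyl)-2,2-dimethyl-4-oxo-4H-1,3-dioxin-6-yl]-3-oxobutanethioate F4. O-Methylation of its enol (Me2SO4, Cs2CO3, DMF) can only occur at the ketone oxygen, since the thioester carbonyl cannot be alkylated, and gives S-ethyl (E)-4-[5-({[tert-butyl(dimethyl)silyl]oxy}methyl)-2,2-dimethyl-4-oxo-4H-1,3-dioxin-6-yl]-3-methoxybut-2-enethioate F5. Fukuyama coupling of F5 with n-PrZnI (PdCl2(PPh3)2, catalytic) then gives ketone 19.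

Step 10 (union). The ambident triketonate may be alkylated at oxygen or twice at C6, or bromide 20 may be lost by 1,4-elimination of HBr followed by electrocyclisation of the resulting triene. The fallback forms the same bond by palladium-catalysed allylic alkylation, in which any O-allylated enol ether can re-ionise and funnel to the C-alkylated product. It sets out from silyl ether 19. Buffered HF·pyridine gives 5-(hydroxymethyl)-6-[(E)-2-methoxy-4-oxohept-2-en-1-yl]-2,2-dimethyl-4H-1,3-dioxin-4-one F6. ClCO2Me and pyridine give {6-[(E)-2-methoxy-4-oxohept-2-en-1-yl]-2,2-dimethyl-4-oxo-4H-1,3-dioxin-5-yl}methyl methyl carbonate F7. Pd(PPh3)4 (zerovalent palladium, catalytic) in THF with 8 should then give 21 (Tsuji–Trost reaction; the methoxide released with CO2 deprotonates 8), and the route is rejoined at 21.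

**Further compounds**

F1 | step 12 | 1-(2,4-dihydroxy-6-methoxyphenyl)butan-1-one | CCCC(=O)c1c(O)cc(O)cc1OC
F2 | step 12 | (R)-2-butanoyl-6-[(dimethylamino)methyl]-3,5-dihydroxy-4-methyl-4-(3-methylbut-2-en-1-yl)cyclohexa-2,5-dien-1-one | CCCC(=O)C1=C(O)[C@](C)(CC=C(C)C)C(O)=C(CN(C)C)C1=O
F3 | step 8 | 2-[5-({[tert-butyl(dimethyl)silyl]oxy}methyl)-2,2-dimethyl-4-oxo-4H-1,3-dioxin-6-yl]acetic acid | OC(=O)CC1=C(CO[Si](C)(C)C(C)(C)C)C(=O)OC(C)(C)O1
F4 | step 8 | S-ethyl 4-[5-({[tert-butyl(dimethyl)silyl]oxy}methyl)-2,2-dimethyl-4-oxo-4H-1,3-dioxin-6-yl]-3-oxobutanethioate | CCSC(=O)CC(=O)CC1=C(CO[Si](C)(C)C(C)(C)C)C(=O)OC(C)(C)O1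
F5 | step 8 | S-ethyl (E)-4-[5-({[tert-butyl(dimethyl)silyl]oxy}methyl)-2,2-dimethyl-4-oxo-4H-1,3-dioxin-6-yl]-3-methoxybut-2-enethioate | CCSC(=O)/C=C(OC)\CC1=C(CO[Si](C)(C)C(C)(C)C)C(=O)OC(C)(C)O1
F6 | step 10 | 5-(hydroxymethyl)-6-[(E)-2-methoxy-4-oxohept-2-en-1-yl]-2,2-dimethyl-4H-1,3-dioxin-4-one | CCCC(=O)/C=C(OC)\CC1=C(CO)C(=O)OC(C)(C)O1
F7 | step 10 | {6-[(E)-2-methoxy-4-oxohept-2-en-1-yl]-2,2-dimethyl-4-oxo-4H-1,3-dioxin-5-yl}methyl methyl carbonate | CCCC(=O)/C=C(OC)\CC1=C(COC(=O)OC)C(=O)OC(C)(C)O1
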